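**Retrosynthetic overview**

- The target is (5S,9R,10S,13S)-15-acetoxylabd-7-en-17-oic acid (labdane numbering; 5α-H, 9α-H, 10β-CH3). The plan rests on ring B: C6–C7–C8(C17)–C9, with the C11–C16 chain on C9, is an alkylidene acetoacetate, and C10 is the only enolisable carbon of a ring A ketone whose carbonyl is C5.
- Late stage: the acid comes from its tert-butyl ester, C7=C8 from the C7 enol triflate of a cyclic β-keto ester, and 5α-H from hydrogenation of C5=C6.
- Key disconnection: C9–C10 (auxiliary-controlled Michael addition of the 1-phenylethylamine imine of 2,2,6-trimethylcyclohexanone) and C5=C6 (dianion aldol condensation). Ring A is bought; ring B is closed in the key step.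
- The acceptor is made from (S)-citronellol (source of C13) by O-benzylation, ozonolysis and Knoevenagel condensation with tert-butyl acetoacetate. C15 is carried as a benzyl ether because an acetate would be enolised or cleaved by the dianion base; the acetate is installed after hydrogenolysis.

Key step: step 5

Assumption: (S)-1-phenylethylamine is taken to induce the same sense at the new quaternary carbon as it does with 2-methylcyclohexanone, which corresponds to the 10β-methyl configuration of the target.

**Route**

Step 1
Reactants: 1 (S)-citronellol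
Product: 2 benzyl (S)-citronellyl ether
Conditions: NaH, BnBr, Bu4NI (cat.), THF, 0→25 °C
Reagents that add atoms: benzyl bromide, BrCc1ccccc1
Why: Williamson etherification of the primary alkoxide installs a C15 protecting group that tolerates the strong base and acid of step 5 and is removed in the hydrogenation of step 6.

Step 2
Reactants: 2 benzyl (S)-citronellyl ether
Product: 3 (4S)-6-(benzyloxy)-4-methylhexanal
Conditions: O3, CH2Cl2, −78 °C (stopped at first excess); PPh3, −78→25 °C
Reagents that add atoms: ozone, [O-][O+]=O
Why: Ozonolysis of the electron-rich trisubstituted alkene with reductive work-up should give the aldehyde that becomes C9, and the C13 stereocentre is not touched.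

Step 3
Reactants: 3 (4S)-6-(benzyloxy)-4-methylhexanal; 4 tert-butyl acetoacetate
Product: 5 tert-butyl (6S)-2-acetyl-8-(benzyloxy)-6-methyloct-2-enoate (E/Z mixture)
Conditions: piperidine (0.1 equiv), AcOH (0.1 equiv), 4 Å MS, CH2Cl2, 0 °C
Reagents that add atoms: none
Why: Knoevenagel condensation under amine–acid catalysis at low temperature should give the alkylidene acetoacetate, and either alkene geometry is usable because C8 carries two acceptor groups and its configuration is erased later.

Step 4
Reactants: 6 2,2,6-trimethylcyclohexanone (racemic); 7 (S)-1-phenylethylamine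
Product: 8 (S)-1-phenyl-N-(2,2,6-trimethylcyclohexylidene)ethanamine
Conditions: TiCl4 (0.6 equiv), Et3N (3 equiv), toluene, 0→110 °C
Reagents that add atoms: none
Why: TiCl4-mediated condensation removes water irreversibly and is the standard way to form ketimines of hindered ketones; the racemic ring stereocentre does not matter because it becomes the sp2 carbon of the reacting enamine.

Step 5
Reactants: 8 (S)-1-phenyl-N-(2,2,6-trimethylcyclohexylidene)ethanamine; 5 tert-butyl (6S)-2-acetyl-8-(benzyloxy)-6-methyloct-2-enoate
Product: 12 tert-butyl 15-(benzyloxy)-7-oxolabd-5-en-17-oate, via Michael adduct imine 9 (not isolated), via seco diketo ester 10 (not isolated), via C5 aldol 11 (not isolated)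
Conditions: THF (concentrated), 25→45 °C; 20% aq AcOH, 25 °C, extractive work-up; crude in THF, LiN(iPr)2 (2.3 equiv), −78→0 °C, AcOH quench; crude, TsOH·H2O (0.1 equiv), toluene, 25 °C
Reagents that add atoms: none
Why: The imine reacts through its only possible secondary enamine (C10=C5, because C4 is quaternary), which adds through C10 to C9 of the doubly activated alkene in a compact aza-ene-like transition state with transfer of the N–H hydrogen to C8, the reaction type known from asymmetric Michael additions of 1-phenylethylamine imines of 2-alkylcycloalkanones to electrophilic alkenes in chiral-imine Robinson annulations. With the benzylic C–H of the auxiliary in the enamine plane towards C4, the phenyl group covers one face, so the (S)-amine should send the acceptor to the face that gives the 10β-methyl configuration. In the cyclic transition state the C11 chain should point away from ring A, where a pseudo-axial C4 methyl group blocks the inside position, and this places C11 and C20 cis on the future ring B (9α-H); both acceptor geometries can adopt this arrangement. Aqueous acetic acid then hydrolyses the C5 imine, and two equivalents of amide base convert the β-keto ester into its 1,3-dianion, whose terminal carbon C6 adds to the non-enolisable C5 ketone in a 6-(enolendo)-exo-trig aldol that closes ring B. Acid-catalysed loss of water from the strained tertiary carbinol can only use a C6 hydrogen, so the C5=C6 enone forms regiospecifically. The step needs carbon rather than nitrogen alkylation and facial control at C10, which the hydrogen-transfer geometry and the auxiliary provide, and it needs an acceptor without a base-sensitive ester, which the benzyl ether at C15 provides.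

Step 6
Reactants: 12 tert-butyl 15-(benzyloxy)-7-oxolabd-5-en-17-oate
Product: 13 tert-butyl 15-hydroxy-7-oxo-5α-labdan-17-oate
Conditions: H2 (3 atm), 10% Pd/C, EtOAc–EtOH, 25 °C
Reagents that add atoms: none
Why: Heterogeneous hydrogenation should deliver hydrogen to C5=C6 from the α face, opposite the axial C20 and 4β methyl groups, setting the trans ring fusion (5α-H), and the same catalyst hydrogenolyses the benzyl ether while ketone and tert-butyl ester stay intact.

Step 7
Reactants: 13 tert-butyl 15-hydroxy-7-oxo-5α-labdan-17-oate
Product: 14 tert-butyl 15-acetoxy-7-oxo-5α-labdan-17-oate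
Conditions: Ac2O, pyridine, CH2Cl2, 0→25 °C
Reagents that add atoms: acetic anhydride, CC(=O)OC(C)=O
Why: Acylation of the primary alcohol in pyridine without a nucleophilic catalyst should install the C15 acetate without O-acylating the β-keto ester.

Step 8
Reactants: 14 tert-butyl 15-acetoxy-7-oxo-5α-labdan-17-oate
Product: 15 tert-butyl 15-acetoxy-7-(trifluoromethylsulfonyloxy)labd-7-en-17-oate
Conditions: NaH (1.1 equiv), PhNTf2, THF, 0→25 °C
Reagents that add atoms: N-phenylbis(trifluoromethanesulfonimide), O=S(=O)(N(c1ccccc1)S(=O)(=O)C(F)(F)F)C(F)(F)F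
Why: One equivalent of hydride removes only the C8 hydrogen of the β-keto ester, and O-sulfonylation of that enolate fixes the double bond between C7 and C8 regiospecifically without touching C9.

Step 9
Reactants: 15 tert-butyl 15-acetoxy-7-(trifluoromethylsulfonyloxy)labd-7-en-17-oate
Product: 16 tert-butyl 15-acetoxylabd-7-en-17-oate
Conditions: Pd(OAc)2 (5 mol%), PPh3 (10 mol%), HCO2H, Bu3N, DMF, 60 °C
Reagents that add atoms: none
Why: Palladium-catalysed formate reduction of the enol triflate (oxidative addition, decarboxylation of formate to a palladium hydride, reductive elimination) replaces the triflate by hydrogen without moving the double bond and leaves both esters intact.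

Step 10
Reactants: 16 tert-butyl 15-acetoxylabd-7-en-17-oate
Product: 17 (5S,9R,10S,13S)-15-acetoxylabd-7-en-17-oic acid (CNP0412535.1)
Conditions: CF3CO2H–CH2Cl2 (1:3), 0→25 °C
Reagents that add atoms: none
Why: Acidolysis of the tert-butyl ester through the tert-butyl cation, lost as isobutene, frees the conjugated acid under conditions that spare the primary acetate and the C7=C8 bond.

**Compound list**

1 | (S)-citronellol, (3S)-3,7-dimethyloct-6-en-1-ol | OCC[C@@H](C)CCC=C(C)C | starting material
2 | benzyl (S)-citronellyl ether | c1ccccc1COCC[C@@H](C)CCC=C(C)C | intermediate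
3 | (4S)-6-(benzyloxy)-4-methylhexanal | c1ccccc1COCC[C@@H](C)CCC=O | intermediate
4 | tert-butyl acetoacetate | CC(=O)CC(=O)OC(C)(C)C | starting material
5 | tert-butyl (6S)-2-acetyl-8-(benzyloxy)-6-methyloct-2-enoate, E/Z mixture | c1ccccc1COCC[C@@H](C)CCC=C(C(C)=O)C(=O)OC(C)(C)C | intermediate
6 | 2,2,6-trimethylcyclohexanone, racemic | CC1CCCC(C)(C)C1=O | starting material
7 | (S)-1-phenylethylamine | C[C@H](N)c1ccccc1 | starting material
8 | (S)-1-phenyl-N-(2,2,6-trimethylcyclohexylidene)ethanamine, ring epimers, in equilibrium with its secondary enamine | C[C@H](N=C1C(C)CCCC1(C)C)c1ccccc1 | intermediate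
9 | Michael adduct imine: tert-butyl 2-acetyl-8-(benzyloxy)-6-methyl-3-{1,3,3-trimethyl-2-[(S)-1-phenylethylimino]cyclohexyl}octanoate, C9, C10 and C13 as in the target, C8 unfixed | CC(=O)C(C(=O)OC(C)(C)C)[C@H](CC[C@H](C)CCOCc1ccccc1)[C@@]1(C)CCCC(C)(C)C1=N[C@@H](C)c1ccccc1 | intermediate
10 | seco diketo ester: tert-butyl (3S,6S)-2-acetyl-8-(benzyloxy)-6-methyl-3-[(1R)-1,3,3-trimethyl-2-oxocyclohexyl]octanoate, C2 epimers | CC(=O)C(C(=O)OC(C)(C)C)[C@H](CC[C@H](C)CCOCc1ccccc1)[C@@]1(C)CCCC(C)(C)C1=O | intermediate
11 | C5 aldol: tert-butyl 15-(benzyloxy)-5-hydroxy-7-oxolabdan-17-oate, 9α-H, 10β-methyl, 13S, C5 and C8 unfixed | c1ccccc1COCC[C@@H](C)CC[C@H]1C(C(=O)OC(C)(C)C)C(=O)CC2(O)C(C)(C)CCC[C@]12C | intermediate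
12 | tert-butyl 15-(benzyloxy)-7-oxolabd-5-en-17-oate, 8α-ester (epimerisable), 9α-H, 10β-methyl, 13S | c1ccccc1COCC[C@@H](C)CC[C@H]1[C@H](C(=O)OC(C)(C)C)C(=O)C=C2C(C)(C)CCC[C@]12C | intermediate
13 | tert-butyl 15-hydroxy-7-oxo-5α-labdan-17-oate, 8α-ester (epimerisable), 9α-H, 13S | OCC[C@@H](C)CC[C@H]1[C@H](C(=O)OC(C)(C)C)C(=O)C[C@H]2C(C)(C)CCC[C@]12C | intermediate
14 | tert-butyl 15-acetoxy-7-oxo-5α-labdan-17-oate | CC(=O)OCC[C@@H](C)CC[C@H]1[C@H](C(=O)OC(C)(C)C)C(=O)C[C@H]2C(C)(C)CCC[C@]12C | intermediate
15 | tert-butyl 15-acetoxy-7-(trifluoromethylsulfonyloxy)labd-7-en-17-oate, 5α-H, 9α-H, 13S | CC(=O)OCC[C@@H](C)CC[C@H]1C(C(=O)OC(C)(C)C)=C(OS(=O)(=O)C(F)(F)F)C[C@H]2C(C)(C)CCC[C@]12C | intermediate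
16 | tert-butyl 15-acetoxylabd-7-en-17-oate, 5α-H, 9α-H, 13S | CC(=O)OCC[C@@H](C)CC[C@H]1C(C(=O)OC(C)(C)C)=CC[C@H]2C(C)(C)CCC[C@]12C | intermediate
17 | (5S,9R,10S,13S)-15-acetoxylabd-7-en-17-oic acid | CC(=O)OCC[C@@H](C)CC[C@H]1C(C(=O)O)=CC[C@H]2C(C)(C)CCC[C@]12C | target

**Step count**

Total: 10 steps. Longest linear sequence: 9 steps (steps 1, 2, 3, 5, 6, 7, 8, 9, 10 from (S)-citronellol).

**Steps most likely to fail**

Step 5. Carbon–carbon bond formation may be slow because the reacting enamine conformer is crowded by the C4 gem-dimethyl group. The basic imine may deconjugate the acceptor, facial selectivity at C10 or C9 may be poor, and the tertiary aldol may cleave by retro-aldol instead of dehydrating. The fallback sets out from 6 and 5 and comes back at 10. Ketone 6 is converted (LiN(iPr)2, Me3SiCl, THF, −78 °C) into its only possible silyl enol ether, trimethyl[(2,6,6-trimethylcyclohex-1-en-1-yl)oxy]silane F1. A Lewis-acid-promoted Mukaiyama–Michael addition of this enol ether to 5 (Sc(OTf)3 cat., CH2Cl2, −78→0 °C, aqueous work-up) should give the diketo ester 10 as a mixture of C9/C10 diastereomers. This mixture is cyclised and dehydrated as in the second half of step 5, and the diastereomers of 12 are separated by chromatography. Auxiliary control of C10 is given up in this fallback.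

Step 6. Hydrogen may be delivered with poor facial selectivity to the congested C5=C6 bond, giving cis-fused material, or the reduction may stall. The fallback sets out from 12 and comes back at 16; it moves the radical to C5 so that the ring fusion is set by a hydrogen-atom transfer that favours the trans-decalin.
- Luche reduction of 12 (NaBH4, CeCl3·7H2O, MeOH, −20 °C) gives the allylic alcohol tert-butyl 15-(benzyloxy)-7-hydroxylabd-5-en-17-oate F2.
- Manganese-hydride hydrogen-atom-transfer hydrogenation (Mn(dpm)3 cat., PhSiH3, tBuOOH, iPrOH, 25 °C) adds a hydrogen atom to C6 and quenches the tertiary C5 radical from the α face. This should give tert-butyl 15-(benzyloxy)-7-hydroxy-5α-labdan-17-oate F3.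
- Hydrogenolysis (H2, 10% Pd/C, EtOH) gives the diol tert-butyl 7,15-dihydroxy-5α-labdan-17-oate F4.
- Ac2O, pyridine and DMAP give tert-butyl 7,15-diacetoxy-5α-labdan-17-oate F5.
- DBU (toluene, 80 °C) eliminates the C7 acetate through the ester enolate (E1cB) to give 16, and step 10 follows.

Step 4. Condensation of the doubly α-substituted ketone with the α-branched amine may stay incomplete. The fallback sets out from 6 and comes back at 8. The ketone is converted (LiN(iPr)2, PhNTf2, THF, −78→0 °C) into 2,6,6-trimethylcyclohex-1-en-1-yl trifluoromethanesulfonate F6. Palladium-catalysed C–N coupling of this triflate with 7 (Pd2(dba)3, BINAP, Cs2CO3, toluene, 100 °C) should give the secondary enamine, which is the reacting tautomer of 8 and enters step 5 as such.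

**Further compounds**

F1 | step 5 | trimethyl[(2,6,6-trimethylcyclohex-1-en-1-yl)oxy]silane | CC1=C(O[Si](C)(C)C)C(C)(C)CCC1
F2 | step 6 | tert-butyl 15-(benzyloxy)-7-hydroxylabd-5-en-17-oate (C7 epimers) | c1ccccc1COCC[C@@H](C)CC[C@H]1[C@H](C(=O)OC(C)(C)C)C(O)C=C2C(C)(C)CCC[C@]12C
F3 | step 6 | tert-butyl 15-(benzyloxy)-7-hydroxy-5α-labdan-17-oate | c1ccccc1COCC[C@@H](C)CC[C@H]1[C@H](C(=O)OC(C)(C)C)C(O)C[C@H]2C(C)(C)CCC[C@]12C
F4 | step 6 | tert-butyl 7,15-dihydroxy-5α-labdan-17-oate | OCC[C@@H](C)CC[C@H]1[C@H](C(=O)OC(C)(C)C)C(O)C[C@H]2C(C)(C)CCC[C@]12C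
F5 | step 6 | tert-butyl 7,15-diacetoxy-5α-labdan-17-oate | CC(=O)OCC[C@@H](C)CC[C@H]1[C@H](C(=O)OC(C)(C)C)C(OC(C)=O)C[C@H]2C(C)(C)CCC[C@]12C
F6 | step 4 | 2,6,6-trimethylcyclohex-1-en-1-yl trifluoromethanesulfonate | CC1=C(OS(=O)(=O)C(F)(F)F)C(C)(C)CCC1
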